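## Retrosynthetic overview

1. Target acid ⇐ its tert-butyl ester (acidolysis, last step; the stereocenter is not touched).
2. Butenolide ring (the only ring) and the C5 stereocenter ⇐ 14-acetoxytetradecanal + a (Z)-β-triflyloxy fumarate diester. The C4–C5 bond is made by a catalytic asymmetric nickel/chromium reductive coupling in which the triflate-bearing β-carbon acts as a β-acylvinyl anion (homoenolate) equivalent toward the aldehyde carbon. The new alkoxide closes the lactone onto the cis ethyl ester in the same flask.
3. Alkenyl triflate ⇐ tert-butyl ethyl oxalylpropionate (chelation-controlled enol triflation) ⇐ ethyl propanoate + di-tert-butyl oxalate (crossed Claisen).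
4. Aldehyde ⇐ tetradecane-1,14-diol (monoacetylation, then oxidation).
5. Ring order: one ring, formed in the coupling step together with the stereocenter.

Assumption: metal enolates, metal alkoxides and catalyst-bound organometallic species are treated as forms of the numbered compounds and are not numbered on their own.

Assumption: the (S)-configured sulfonamide ligand is taken to deliver the alkenyl group to the Si face of the aldehyde (which gives R at C5); this is checked on the first batch by chiral HPLC and optical rotation, and the mirror-image ligand is used if the sense is the opposite.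

## Route

Step 1
Reactants: 1 tetradecane-1,14-diol
Product: 2 14-hydroxytetradecyl acetate
Conditions: Ac2O (1.0 equiv), pyridine (1.5 equiv), 4-(dimethylamino)pyridine (1 mol%), THF, 40 °C
Reagents that add atoms: acetic anhydride, CC(=O)OC(C)=O
Why: Nucleophilic acyl substitution (O-acetylation) with one equivalent of anhydride gives the statistical monoacetate (about half of the material) because the two remote hydroxyls react independently; diol and diacetate are separated and recycled.

Step 2
Reactants: 2 14-hydroxytetradecyl acetate
Product: 3 14-oxotetradecyl acetate (14-acetoxytetradecanal)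
Conditions: 2,2,6,6-tetramethylpiperidin-1-oxyl (TEMPO, 10 mol%), PhI(OAc)2 (1.1 equiv), CH2Cl2, rt
Reagents that add atoms: none
Why: TEMPO/oxoammonium-catalysed alcohol oxidation stops at the aldehyde in the absence of water and leaves the acetate alone.

Step 3
Reactants: 4 ethyl propanoate, 5 di-tert-butyl oxalate
Product: 6 4-tert-butyl 1-ethyl 2-methyl-3-oxobutanedioate (racemic, keto/enol mixture)
Conditions: LiN(iPr)2 (1.05 equiv), THF, −78 °C; add to 5 (1.3 equiv), THF, −78 → −20 °C; 1 M HCl
Reagents that add atoms: none
Why: Crossed Claisen condensation: the preformed lithium enolate of 4 attacks the non-enolisable, doubly activated oxalate 5 (kept in excess), and the expelled tert-butoxide deprotonates the new β-keto ester, which shields its ketone from a second addition until the acid quench.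

Step 4
Reactants: 6 4-tert-butyl 1-ethyl 2-methyl-3-oxobutanedioate
Product: 7 4-tert-butyl 1-ethyl (2Z)-2-methyl-3-{[(trifluoromethyl)sulfonyl]oxy}but-2-enedioate (triflate cis to CO2Et, the two esters trans)
Conditions: NaH (1.1 equiv), Et2O, 0 °C; Tf2O (1.1 equiv), −20 → 0 °C
Reagents that add atoms: trifluoromethanesulfonic anhydride, O=S(=O)(OS(=O)(=O)C(F)(F)F)C(F)(F)F
Why: O-Sulfonylation of the sodium enolate (enol triflate formation): the enolate oxygen and the ethyl ester carbonyl are held cis in a six-membered sodium chelate, so the triflate ends up cis to CO2Et, the Z geometry needed for lactone closure.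

Step 5
Reactants: 3 14-oxotetradecyl acetate, 7 4-tert-butyl 1-ethyl (2Z)-2-methyl-3-{[(trifluoromethyl)sulfonyl]oxy}but-2-enedioate (1.4 equiv)
Product: 9 tert-butyl (2R)-2-[13-(acetyloxy)tridecyl]-4-methyl-5-oxo-2,5-dihydrofuran-3-carboxylate, via open-chain hydroxy diester 8 (not isolated)
Conditions: CrCl2 (10 mol%), (S)-N-[2-(4-isopropyl-4,5-dihydrooxazol-2-yl)-6-methylphenyl]methanesulfonamide (11 mol%), Et3N (20 mol%), NiCl2(2,9-dimethyl-1,10-phenanthroline) (3 mol%), Mn powder (2 equiv), Cp2ZrCl2 (1.2 equiv), LiCl (2 equiv), MeCN, rt; aq. NaHCO3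
Reagents that add atoms: none
Why: Proposed new method: a catalytic asymmetric Nozaki–Hiyama–Kishi (nickel/chromium) alkenylation in which zerovalent nickel inserts into the C–OTf bond of 7 with retention, the alkenyl group passes to trivalent chromium held by the chiral sulfonamide and adds to the Si face of 3 to set C5 as R, and the zirconium-bound alkoxide of 8 then closes onto the cis ethyl ester to give the butenolide; the carbon that carried the triflate is the acceptor (β) carbon of the lactone carbonyl, so it is used with reversed polarity as a β-acylvinyl anion (homoenolate) equivalent against the electrophilic aldehyde carbon; the closest known reaction types are the Kishi catalytic asymmetric nickel/chromium coupling of alkenyl iodides and triflates with aldehydes and the butenolide-forming coupling of (Z)-β-iodoacrylates, and what is new is a tetrasubstituted alkenyl triflate that carries an ester on the metalated carbon.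

Step 6
Reactants: 9 tert-butyl (2R)-2-[13-(acetyloxy)tridecyl]-4-methyl-5-oxo-2,5-dihydrofuran-3-carboxylate
Product: 10 (2R)-2-[13-(acetyloxy)tridecyl]-4-methyl-5-oxo-2,5-dihydrofuran-3-carboxylic acid (target)
Conditions: CF3CO2H/CH2Cl2 (1:4), 0 °C → rt
Reagents that add atoms: none
Why: Acidolysis of the tert-butyl ester (E1 loss of isobutene) frees the acid; the acetate, the lactone and the C5 stereocenter (no base, and no ionisable C–O bond next to the electron-poor alkene) are untouched.

## Compound list

1 | tetradecane-1,14-diol | OCCCCCCCCCCCCCCO | starting material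
2 | 14-hydroxytetradecyl acetate | CC(=O)OCCCCCCCCCCCCCCO | intermediate
3 | 14-oxotetradecyl acetate (14-acetoxytetradecanal) | CC(=O)OCCCCCCCCCCCCCC=O | intermediate
4 | ethyl propanoate | CCC(=O)OCC | starting material
5 | di-tert-butyl oxalate | CC(C)(C)OC(=O)C(=O)OC(C)(C)C | starting material
6 | 4-tert-butyl 1-ethyl 2-methyl-3-oxobutanedioate (racemic, enolisable) | CCOC(=O)C(C)C(=O)C(=O)OC(C)(C)C | intermediate
7 | 4-tert-butyl 1-ethyl (2Z)-2-methyl-3-{[(trifluoromethyl)sulfonyl]oxy}but-2-enedioate | CCOC(=O)/C(C)=C(\OS(=O)(=O)C(F)(F)F)C(=O)OC(C)(C)C | intermediate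
8 | 4-tert-butyl 1-ethyl (2E)-3-[(1R)-14-(acetyloxy)-1-hydroxytetradecyl]-2-methylbut-2-enedioate (formed as its zirconium alkoxide) | CC(=O)OCCCCCCCCCCCCC[C@@H](O)/C(C(=O)OC(C)(C)C)=C(/C)C(=O)OCC | intermediate
9 | tert-butyl (2R)-2-[13-(acetyloxy)tridecyl]-4-methyl-5-oxo-2,5-dihydrofuran-3-carboxylate | CC(=O)OCCCCCCCCCCCCC[C@H]1OC(=O)C(C)=C1C(=O)OC(C)(C)C | intermediate
10 | (2R)-2-[13-(acetyloxy)tridecyl]-4-methyl-5-oxo-2,5-dihydrofuran-3-carboxylic acid | CC(=O)OCCCCCCCCCCCCC[C@H]1OC(=O)C(C)=C1C(=O)O | target

## Step count and risks

Total step count: 6. Longest linear sequence: 4 steps (1 → 2 → 3 → 9 → 10, or 4/5 → 6 → 7 → 9 → 10).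

**Step 5 (most likely to fail).** The alkenylchromium is tetrasubstituted and carries an ester on the metalated carbon. It may react as a chromium allenolate, which would leak E/Z geometry; the wrong geometric isomer cannot lactonise. The enantioselectivity on this substrate class is unproven.

Fallback: take the stereocenter from a ketone reduction instead. Setting out from 3, Pinnick oxidation (NaClO2, NaH2PO4, 2-methylbut-2-ene, tBuOH/H2O) gives 14-(acetyloxy)tetradecanoic acid F1, and (COCl)2 with a drop of DMF gives 14-(acetyloxy)tetradecanoyl chloride F2. Nickel-catalysed reductive acyl–alkenyl cross-coupling of F2 with triflate 7 (NiBr2(MeOCH2CH2OMe), 4,4'-di-tert-butyl-2,2'-bipyridine, Mn, N,N-dimethylacetamide, 0 °C) gives the ketone 4-tert-butyl 1-ethyl (2E)-3-[14-(acetyloxy)tetradecanoyl]-2-methylbut-2-enedioate F3. Corey–Bakshi–Shibata reduction ((S)-2-methyl-CBS-oxazaborolidine, catecholborane, toluene, −78 °C, the alkenyl group acting as the large group) gives the R alcohol 8, which closes with a trace of TsOH to 9, where the route is rejoined.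

**Step 4.** The E/Z ratio of the enol triflate and its stability to hydrolysis are the concerns.

Fallback: use an alkenyl bromide whose geometry comes from an anti-addition/anti-elimination sequence. Commercial dimethyl citraconate (dimethyl (2Z)-2-methylbut-2-enedioate) is brominated (Br2, CH2Cl2, dark, rt, ionic anti addition) to racemic dimethyl (2RS,3RS)-2,3-dibromo-2-methylbutanedioate F4. Et3N (CH2Cl2, 0 °C, anti elimination of the C3 hydrogen and the C2 bromine) gives dimethyl (2Z)-2-bromo-3-methylbut-2-enedioate F5, with bromine cis to the distal ester; any geometric isomer from radical leakage is removed by chromatography. The fallback sets out from 3: F5 takes the place of 7 in the step 5 coupling and gives dimethyl (2E)-2-[(1R)-14-(acetyloxy)-1-hydroxytetradecyl]-3-methylbut-2-enedioate F6, which lactonises in the flask to methyl (2R)-2-[13-(acetyloxy)tridecyl]-4-methyl-5-oxo-2,5-dihydrofuran-3-carboxylate F7. SN2 demethylation (LiI, EtOAc, reflux; the carboxylate of the electron-poor acid is the best leaving group and the primary acetate is not attacked) gives the target 10 directly.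

**Step 3.** The crossed Claisen on the hindered oxalate may give incomplete acylation or a second addition to the new ketone.

Fallback: build the same keto diester by aldol addition and oxidation. tert-Butyl 2-oxoacetate F8 is made by NaIO4 cleavage of commercial di-tert-butyl L-tartrate (CH2Cl2/H2O). Setting out from 4, its lithium enolate (LiN(iPr)2, THF, −78 °C) adds to F8 to give 4-tert-butyl 1-ethyl 3-hydroxy-2-methylbutanedioate F9 (diastereomer mixture, of no consequence). Dess–Martin periodinane (CH2Cl2, rt) oxidises F9 to 6, where the route is rejoined.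

## Further compounds

F1 | step 5 | 14-(acetyloxy)tetradecanoic acid | CC(=O)OCCCCCCCCCCCCCC(=O)O
F2 | step 5 | 14-(acetyloxy)tetradecanoyl chloride | CC(=O)OCCCCCCCCCCCCCC(Cl)=O
F3 | step 5 | 4-tert-butyl 1-ethyl (2E)-3-[14-(acetyloxy)tetradecanoyl]-2-methylbut-2-enedioate | CC(=O)OCCCCCCCCCCCCCC(=O)/C(C(=O)OC(C)(C)C)=C(/C)C(=O)OCC
F4 | step 4 | dimethyl (2RS,3RS)-2,3-dibromo-2-methylbutanedioate (racemic; one enantiomer drawn) | COC(=O)[C@H](Br)[C@@](C)(Br)C(=O)OC
F5 | step 4 | dimethyl (2Z)-2-bromo-3-methylbut-2-enedioate | COC(=O)/C(C)=C(\Br)C(=O)OC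
F6 | step 4 | dimethyl (2E)-2-[(1R)-14-(acetyloxy)-1-hydroxytetradecyl]-3-methylbut-2-enedioate | CC(=O)OCCCCCCCCCCCCC[C@@H](O)/C(C(=O)OC)=C(/C)C(=O)OC
F7 | step 4 | methyl (2R)-2-[13-(acetyloxy)tridecyl]-4-methyl-5-oxo-2,5-dihydrofuran-3-carboxylate | CC(=O)OCCCCCCCCCCCCC[C@H]1OC(=O)C(C)=C1C(=O)OC
F8 | step 3 | tert-butyl 2-oxoacetate | CC(C)(C)OC(=O)C=O
F9 | step 3 | 4-tert-butyl 1-ethyl 3-hydroxy-2-methylbutanedioate (diastereomer mixture) | CCOC(=O)C(C)C(O)C(=O)OC(C)(C)C
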